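**Strategy**

Everything rests on cutting ring B of the depside at C1–C2 and C5–C6. Its C1 carbonyl and C6 pentyl chain are the two ends of an oct-2-ynoate, and its C2 oxygen, C3 chlorine and C4 methoxyl lie on a 2-chloro-1,3-dimethoxy-1-silyloxybutadiene. One (4+2) benzannulation should therefore build the whole pentasubstituted ring B, chlorine in place between the two oxygens, directly on the O4 ester of ring A. The dienophile is benzyl olivetolate acylated at its free 4-hydroxyl by oct-2-ynoic acid, with the chelated 2-hydroxyl capped as a triethylsilyl ether that falls off in the acidic work-up, so that a single benzyl ester remains to be cleaved.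

Key step: step 6

Remark on the chemistry: the 2-hydroxyl of ring A is carried as a silyl ether and not as a benzyl ether, because alkylation of a 2,4-dihydroxybenzoate goes first to the 4-hydroxyl; a 2-O-benzyl-4-hydroxy ester would need a protect–deprotect detour, whereas acylation of the 4-hydroxyl of the benzyl ester is innately selective.

Assumption: the double-bond geometry of the enol ether, of its lithium dienolate and of the diene is not controlled; each is drawn as one isomer, and any mixture converges because the geometry is erased on aromatisation. Intermediates with a single stereocentre are racemic.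

**Route**

Step 1
Reactants: 1 olivetolic acid (2,4-dihydroxy-6-pentylbenzoic acid)
Product: 2 benzyl 2,4-dihydroxy-6-pentylbenzoate
Conditions: BnBr (1.05 equiv), KHCO3, DMF, rt
Reagents that add atoms: benzyl bromide, BrCc1ccccc1
Why: Carboxylate O-alkylation (SN2), in which KHCO3 deprotonates only the carboxylic acid, so that benzyl bromide should esterify it and leave both phenols free, while the mild conditions avoid decarboxylation of the resorcylic acid.

Step 2
Reactants: 2 benzyl 2,4-dihydroxy-6-pentylbenzoate; 3 oct-2-ynoic acid
Product: 4 benzyl 2-hydroxy-4-(oct-2-ynoyloxy)-6-pentylbenzoate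
Conditions: DCC, DMAP (cat.), CH2Cl2, 0 °C to rt
Reagents that add atoms: none
Why: Steglich esterification, in which the 2-hydroxyl is tied up in a hydrogen bond to the neighbouring ester carbonyl, so that only the free and more acidic 4-hydroxyl should be acylated by the carbodiimide-activated ynoic acid, and catalytic DMAP at low temperature should not isomerise the alk-2-ynoate.

Step 3
Reactants: 4 benzyl 2-hydroxy-4-(oct-2-ynoyloxy)-6-pentylbenzoate
Product: 5 benzyl 4-(oct-2-ynoyloxy)-6-pentyl-2-(triethylsilyloxy)benzoate
Conditions: Et3SiOTf, 2,6-lutidine, CH2Cl2, −78 to 0 °C; chromatography on Et3N-washed SiO2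
Reagents that add atoms: triethylsilyl trifluoromethanesulfonate, CC[Si](CC)(CC)OS(=O)(=O)C(F)(F)F
Why: O-Silylation of a chelated phenol with a silyl triflate and a hindered, non-nucleophilic base that can neither add to the ynoate nor cleave the aryl ester, which removes the only acidic proton that could quench the ketene acetal diene in step 6.

Step 4
Reactants: 6 methyl 2-chloro-3-oxobutanoate (methyl 2-chloroacetoacetate)
Product: 8 methyl (2Z)-2-chloro-3-methoxybut-2-enoate, via dimethyl ketal 7 (not isolated)
Conditions: HC(OMe)3, H2SO4 (cat.), rt; then 110 °C with distillation of the volatiles, vacuum distillation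
Reagents that add atoms: trimethyl orthoformate, COC(OC)OC
Why: Acid-catalysed ketalisation by an orthoformate followed by loss of methanol (enol ether formation from a beta-keto ester), with conjugation to the ester steering the elimination towards C2, and a deconjugated isomer would give the same dienolate in step 5.

Step 5
Reactants: 8 methyl (2Z)-2-chloro-3-methoxybut-2-enoate
Product: 10 (1E)-2-chloro-1,3-dimethoxy-1-(trimethylsilyloxy)buta-1,3-diene, via lithium dienolate 9 (not isolated)
Conditions: LiN(iPr)2, THF, −78 °C; then Me3SiCl, −78 °C to rt; pentane, filtration under Ar, bulb-to-bulb distillation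
Reagents that add atoms: chlorotrimethylsilane, C[Si](C)(C)Cl
Why: Gamma-deprotonation of the beta-methoxy enoate to the extended ester enolate and O-silylation (vinylogous silyl ketene acetal formation), as practised on non-halogenated 3-alkoxybut-2-enoates, the hindered amide base leaving the vinylic C–Cl bond alone at −78 °C.

Step 6
Reactants: 5 benzyl 4-(oct-2-ynoyloxy)-6-pentyl-2-(triethylsilyloxy)benzoate; 10 (1E)-2-chloro-1,3-dimethoxy-1-(trimethylsilyloxy)buta-1,3-diene
Product: 13 benzyl 4-[(3-chloro-2-hydroxy-4-methoxy-6-pentylbenzoyl)oxy]-2-hydroxy-6-pentylbenzoate, via ketal cycloadduct 11 (not isolated), via triethylsilyl ether 12 (not isolated)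
Conditions: 10 (3 equiv), xylene, 130 °C, sealed tube, Ar; then 2 M aq. HCl, THF, rt
Reagents that add atoms: none
Why: Normal-electron-demand Diels–Alder benzannulation of a 1-alkoxy-1-silyloxy-1,3-diene with an acetylenic ester, the known route to resorcylates: the HOMO of diene 10 is largest at its CH2 terminus (C4) and the LUMO of ynoate 5 at the pentyl-bearing beta carbon, so C4 should bond to the beta carbon (C5–C6 of ring B) and the ketene acetal carbon C1 to the alpha carbon (C1–C2 of ring B). Ring B closes in this one intermolecular (4+2) event, concerted but asynchronous, or at the stepwise limit by vinylogous Mukaiyama–Michael addition followed by six-membered Claisen-type closure of the allenoate onto the oxocarbenium carbon, and both paths lead to cycloadduct 11. Aqueous acid removes Me3Si from the mixed ketal, the hemiketal expels methanol to a cyclohexa-2,5-dienone, and this tautomerises through its C5 methylene to the chelated phenol of 12, whose aryl triethylsilyl ether on ring A the same acid then cleaves to give 13. No stereocentre has to be controlled, since the single ketal stereocentre of 11 forms racemic and is destroyed on aromatisation. The only selectivity needed is regiochemical, and it is secured by the matched polarisation of ketene acetal and ynoate, reinforced by the electron-poor aryl ester, which lowers the LUMO relative to an alkyl ynoate. Chlorine and methoxyl arrive on the diene, so no arene has to be chlorinated between two oxygens.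

Step 7
Reactants: 13 benzyl 4-[(3-chloro-2-hydroxy-4-methoxy-6-pentylbenzoyl)oxy]-2-hydroxy-6-pentylbenzoate
Product: 14 4-[(3-chloro-2-hydroxy-4-methoxy-6-pentylbenzoyl)oxy]-2-hydroxy-6-pentylbenzoic acid
Conditions: H2 (1 atm), Pd/C (10% Pd on carbon), EtOAc, rt, stopped at full conversion
Reagents that add atoms: none
Why: Catalytic hydrogenolysis of a benzyl ester, which should be much faster than hydrodechlorination of an electron-rich aryl chloride over Pd/C in neutral ethyl acetate without base, while the hindered depside ester and the methyl ether are inert.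

**Compound list**

1 | olivetolic acid (2,4-dihydroxy-6-pentylbenzoic acid) | CCCCCc1cc(O)cc(O)c1C(=O)O | starting material
2 | benzyl 2,4-dihydroxy-6-pentylbenzoate | CCCCCc1cc(O)cc(O)c1C(=O)OCc1ccccc1 | intermediate
3 | oct-2-ynoic acid | CCCCCC#CC(=O)O | starting material
4 | benzyl 2-hydroxy-4-(oct-2-ynoyloxy)-6-pentylbenzoate | CCCCCC#CC(=O)Oc1cc(CCCCC)c(C(=O)OCc2ccccc2)c(O)c1 | intermediate
5 | benzyl 4-(oct-2-ynoyloxy)-6-pentyl-2-(triethylsilyloxy)benzoate | CCCCCC#CC(=O)Oc1cc(CCCCC)c(C(=O)OCc2ccccc2)c(O[Si](CC)(CC)CC)c1 | intermediate
6 | methyl 2-chloro-3-oxobutanoate (methyl 2-chloroacetoacetate, racemic) | CC(=O)C(Cl)C(=O)OC | starting material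
7 | methyl 2-chloro-3,3-dimethoxybutanoate (racemic, not isolated) | COC(=O)C(Cl)C(C)(OC)OC | intermediate
8 | methyl (2Z)-2-chloro-3-methoxybut-2-enoate | CO/C(C)=C(\Cl)C(=O)OC | intermediate
9 | lithium (1Z)-2-chloro-1,3-dimethoxybuta-1,3-dien-1-olate (same spatial arrangement as 10, not isolated) | C=C(OC)/C(Cl)=C(/OC)[O-].[Li+] | intermediate
10 | (1E)-2-chloro-1,3-dimethoxy-1-(trimethylsilyloxy)buta-1,3-diene | C=C(OC)/C(Cl)=C(/OC)O[Si](C)(C)C | intermediate
11 | benzyl 4-{[5-chloro-4,6-dimethoxy-2-pentyl-6-(trimethylsilyloxy)cyclohexa-1,4-diene-1-carbonyl]oxy}-6-pentyl-2-(triethylsilyloxy)benzoate (racemic at the ketal carbon, not isolated) | CCCCCC1=C(C(=O)Oc2cc(CCCCC)c(C(=O)OCc3ccccc3)c(O[Si](CC)(CC)CC)c2)C(OC)(O[Si](C)(C)C)C(Cl)=C(OC)C1 | intermediate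
12 | benzyl 4-[(3-chloro-2-hydroxy-4-methoxy-6-pentylbenzoyl)oxy]-6-pentyl-2-(triethylsilyloxy)benzoate (not isolated) | CCCCCc1cc(OC(=O)c2c(CCCCC)cc(OC)c(Cl)c2O)cc(O[Si](CC)(CC)CC)c1C(=O)OCc1ccccc1 | intermediate
13 | benzyl 4-[(3-chloro-2-hydroxy-4-methoxy-6-pentylbenzoyl)oxy]-2-hydroxy-6-pentylbenzoate | CCCCCc1cc(OC(=O)c2c(CCCCC)cc(OC)c(Cl)c2O)cc(O)c1C(=O)OCc1ccccc1 | intermediate
14 | 4-[(3-chloro-2-hydroxy-4-methoxy-6-pentylbenzoyl)oxy]-2-hydroxy-6-pentylbenzoic acid | CCCCCc1cc(OC(=O)c2c(CCCCC)cc(OC)c(Cl)c2O)cc(O)c1C(=O)O | target

**Summary**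

Total step count: 7. Longest linear sequence: 5 steps (steps 1, 2, 3, 6 and 7); steps 4 and 5 form the second branch, which joins at step 6.

**Steps most likely to fail**

Step 6. The 3-alkyl ynoate may be too sluggish a dienophile, the chloro diene may decompose or undergo silyl migration at the temperature required, or the addition may take the reversed orientation. The fallback sets out from 2 and builds ring B on an arene before a classical depside condensation. MeI and K2CO3 in acetone should methylate the free 4-hydroxyl of 2 to give benzyl 2-hydroxy-4-methoxy-6-pentylbenzoate F1. SO2Cl2 in Et2O at 0 °C should chlorinate F1, and chromatography would separate benzyl 3-chloro-2-hydroxy-4-methoxy-6-pentylbenzoate F2 from regioisomeric chloride. Hydrogenolysis (H2, Pd/C, EtOAc) should then free 3-chloro-2-hydroxy-4-methoxy-6-pentylbenzoic acid F3. Condensation of F3 with a second portion of 2 by (CF3CO)2O in toluene at rt, which acylates the unchelated 4-hydroxyl, comes back to the route at 13.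

Step 5. The alpha-chloro dienolate may decompose, silylation may occur on carbon instead of oxygen, or the ketene acetal may hydrolyse during isolation. The fallback sets out from 6 and switches to the better-precedented 1,3-bis(silyloxy)diene class. Me3SiCl and Et3N in toluene should give methyl (2E)-2-chloro-3-(trimethylsilyloxy)but-2-enoate F4. LiN(iPr)2 and then Me3SiCl in THF at −78 °C should give (1E)-2-chloro-1-methoxy-1,3-bis(trimethylsilyloxy)buta-1,3-diene F5, used crude. F5 and 5 under the thermal conditions and acidic work-up of step 6 should give benzyl 4-[(3-chloro-2,4-dihydroxy-6-pentylbenzoyl)oxy]-2-hydroxy-6-pentylbenzoate F6. Me3SiCHN2 in toluene–MeOH should methylate only the unchelated 4-hydroxyl of ring B, which comes back to the route at 13.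

Step 7. Hydrodechlorination of ring B may compete with cleavage of the benzyl ester. The fallback sets out from 13 and uses BCl3 with pentamethylbenzene in CH2Cl2 at −78 °C, a Lewis-acid debenzylation with a cation scavenger that needs neither hydrogen nor metal. It arrives directly at 14 and makes no new compound (entry F0).

**Further compounds**

F1 | step 6 | benzyl 2-hydroxy-4-methoxy-6-pentylbenzoate | CCCCCc1cc(OC)cc(O)c1C(=O)OCc1ccccc1
F2 | step 6 | benzyl 3-chloro-2-hydroxy-4-methoxy-6-pentylbenzoate | CCCCCc1cc(OC)c(Cl)c(O)c1C(=O)OCc1ccccc1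
F3 | step 6 | 3-chloro-2-hydroxy-4-methoxy-6-pentylbenzoic acid | CCCCCc1cc(OC)c(Cl)c(O)c1C(=O)O
F4 | step 5 | methyl (2E)-2-chloro-3-(trimethylsilyloxy)but-2-enoate | C/C(O[Si](C)(C)C)=C(\Cl)C(=O)OC
F5 | step 5 | (1E)-2-chloro-1-methoxy-1,3-bis(trimethylsilyloxy)buta-1,3-diene | C=C(O[Si](C)(C)C)/C(Cl)=C(/OC)O[Si](C)(C)C
F6 | step 5 | benzyl 4-[(3-chloro-2,4-dihydroxy-6-pentylbenzoyl)oxy]-2-hydroxy-6-pentylbenzoate | CCCCCc1cc(OC(=O)c2c(CCCCC)cc(O)c(Cl)c2O)cc(O)c1C(=O)OCc1ccccc1
F0 | step 7 | none | none
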